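The flavone is opened to its 1,3-diketone and ring A is then cut across C4a–C8a. Ring carbons C5, C6, C7 (with its OMe), C8 and C8a carry the alternating oxygen pattern of C6, C5, C4, C3 and C2 of 4-methoxy-6-methyl-2-pyrone, and C4a is the pyrone methyl carbon, so ring A is a folded form of that lactone. In one operation Mg(OMe)2 unzips the lactone and an intramolecular Claisen condensation re-closes the chain as the symmetric 2,6-dihydroxy-4-methoxyphenyl ketone. The precursor is the pyrone bearing at C6 a 2,4-dioxobutyl chain that ends in the MOM-protected ring B; acid then closes ring C and frees the 3'-OH.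

Key step: step 8

Remark: organolithium intermediates are drawn as monomers with covalent C–Li or O–Li bonds, and 17 is drawn in its neutral keto form although it is present as a magnesium chelate. In step 9 ring closure and MOM loss may occur in either order, and the sequence through 19 is assumed.

Step 1
Reactants: 1 1,2,4-trimethoxybenzene
Product: 3 2,3,6-trimethoxybenzaldehyde, via aryllithium 2 (not isolated)
Conditions: n-BuLi, THF, 0 °C to rt; DMF, 0 °C; aq. NH4Cl
Reagents that add atoms: N,N-dimethylformamide, CN(C)C=O
Why: Directed ortho-metalation: the C3–H of 1 lies between the 2- and 4-methoxy groups, is the most acidic ring proton and is coordinated from both sides, so n-BuLi should lithiate only there, and formylation of 2 with DMF (Bouveault reaction) then gives 3.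

Step 2
Reactants: 3 2,3,6-trimethoxybenzaldehyde
Product: 4 3-bromo-2,5,6-trimethoxybenzaldehyde
Conditions: NBS, DMF, rt
Reagents that add atoms: N-bromosuccinimide, O=C1CCC(=O)N1Br
Why: Electrophilic aromatic bromination: C5 of 3 is para to the 2-methoxy group, ortho to the 6-methoxy group and meta to the formyl group, whereas the only other free position, C4, is para to the deactivating formyl group, so all directing effects should converge on C5.

Step 3
Reactants: 4 3-bromo-2,5,6-trimethoxybenzaldehyde
Product: 6 3-bromo-2,5,6-trimethoxyphenol, via aryl formate 5 (not isolated)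
Conditions: mCPBA, CH2Cl2, 0 °C to rt; aq. NaHCO3 wash; K2CO3 (cat.), MeOH, rt
Reagents that add atoms: 3-chloroperoxybenzoic acid, OOC(=O)c1cccc(Cl)c1
Why: Dakin-type Baeyer–Villiger oxidation: in the Criegee adduct the aryl group, enriched by two ortho-methoxy donors, should migrate in preference to hydride to give formate 5, which catalytic methanolysis cleaves to the phenol while the aryl bromide and the methyl ethers are untouched.

Step 4
Reactants: 6 3-bromo-2,5,6-trimethoxyphenol
Product: 7 1-bromo-2,4,5-trimethoxy-3-(methoxymethoxy)benzene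
Conditions: MOMCl, K2CO3, DMF, 0 °C to rt
Reagents that add atoms: chloromethyl methyl ether, COCCl
Why: Williamson-type O-alkylation of the phenoxide with the small, highly reactive MOMCl should proceed despite the two flanking methoxy groups, and the resulting acetal withstands the organolithium, enolate and Mg(OMe)2 steps ahead yet falls off in the acidic last step.

Step 5
Reactants: 7 1-bromo-2,4,5-trimethoxy-3-(methoxymethoxy)benzene
Product: 9 1-[2,4,5-trimethoxy-3-(methoxymethoxy)phenyl]ethan-1-one, via aryllithium 8 (not isolated)
Conditions: n-BuLi, THF, −78 °C; MeC(O)N(OMe)Me, −78 to 0 °C; aq. NH4Cl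
Reagents that add atoms: N-methoxy-N-methylacetamide, CC(=O)N(C)OC
Why: Bromine–lithium exchange is much faster than any ring deprotonation at −78 °C, and acylation of 8 with the Weinreb amide stops at the ketone stage because the chelated tetrahedral adduct only collapses on work-up.

Step 6
Reactants: 10 4-methoxy-6-methyl-2H-pyran-2-one
Product: 12 (4-methoxy-2-oxo-2H-pyran-6-yl)acetic acid, via lithiated pyrone 11 (not isolated)
Conditions: LiN(iPr)2, THF, −78 °C; CO2 (excess, inverse addition), −78 °C to rt; aq. HCl
Reagents that add atoms: carbon dioxide, O=C=O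
Why: Vinylogous deprotonation of the 6-methyl group by the hindered amide base gives the extended pyrone dienolate 11 (an alkyllithium would instead metalate C3 or add to the lactone), and carboxylation of this carbanion with CO2, done by inverse addition so that the acidic product cannot quench unreacted 11, should give acid 12.

Step 7
Reactants: 12 (4-methoxy-2-oxo-2H-pyran-6-yl)acetic acid; 13 1,1'-carbonyldiimidazole; 9 1-[2,4,5-trimethoxy-3-(methoxymethoxy)phenyl]ethan-1-one
Product: 16 1-(4-methoxy-2-oxo-2H-pyran-6-yl)-4-[2,4,5-trimethoxy-3-(methoxymethoxy)phenyl]butane-2,4-dione, via acyl imidazolide 14 (not isolated), via lithium enolate 15 (not isolated)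
Conditions: 12, CDI, THF, rt; added to 9 (3 equiv), LiN(iPr)2 (3 equiv), THF, −78 °C; −78 to 0 °C; aq. NH4Cl
Reagents that add atoms: none
Why: Crossed Claisen-type C-acylation of a ketone lithium enolate by an acyl imidazolide: three equivalents of 15 are planned because the liberated imidazole and the acidic methylene of 14 or of the diketone product each consume one (a deprotonated 14 can still deliver the acyl group through its ketene), the pyrone lactone is far less electrophilic than the imidazolide at −78 °C, and the surplus ketone 9 should be recoverable.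

Step 8
Reactants: 16 1-(4-methoxy-2-oxo-2H-pyran-6-yl)-4-[2,4,5-trimethoxy-3-(methoxymethoxy)phenyl]butane-2,4-dione
Product: 18 1-(2,6-dihydroxy-4-methoxyphenyl)-3-[2,4,5-trimethoxy-3-(methoxymethoxy)phenyl]propane-1,3-dione, via triketo ester 17 (not isolated)
Conditions: Mg(OMe)2 (excess), MeOH, reflux, N2; cold dilute HCl
Reagents that add atoms: none
Why: Methoxide adds to the lactone carbonyl (pyrone C2) and opens the ring to the magnesium-chelated triketo ester 17, whose enol ether double bond keeps the ring geometry, with ester and keto chain cis, which is E by the CIP rules because OMe outranks CH2. The methylene between the two chain ketones nearest the enoate (C6 of 17, the future C4a) is the most acidic site; its carbanion adds to the ester carbonyl (the future C8a), methoxide is expelled and the resulting cyclohexenedione enolises to aromatic ring A. The closest known reaction type is the Mg(OMe)2-promoted Claisen (Dieckmann-type) aromatisation of 6-(acylmethyl)-4-methoxy-2-pyrones to acylresorcinols, a net isomerisation in which the methanol taken up on ring opening is released again. Ring A closes in the 6-exo-trig mode, a six-membered carbocycle with the attacked C=O outside the new ring. No stereocentre is formed. The step needs Claisen closure from C4a to win over the six-membered aldol closure from C6 onto the ring B ketone (the future C2); the higher acidity of the doubly flanked C4a methylene, magnesium chelation of the tricarbonyl array, which holds this carbanion next to the cis ester, and the poor electrophilicity of the hindered, electron-rich ortho-methoxy aryl ketone should secure it.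

Step 9
Reactants: 18 1-(2,6-dihydroxy-4-methoxyphenyl)-3-[2,4,5-trimethoxy-3-(methoxymethoxy)phenyl]propane-1,3-dione
Product: 20 5,3'-dihydroxy-7,2',4',5'-tetramethoxyflavone, via MOM-protected flavone 19 (not isolated)
Conditions: HCl (3 M in MeOH), reflux
Reagents that add atoms: none
Why: Acid-catalysed cyclodehydration of a 1-(2-hydroxyaryl)-1,3-diketone, the closing stage of the Baker–Venkataraman flavone synthesis: either of the two equivalent phenols adds to the ring B ketone (6-exo-trig hemiketal formation) and loss of water forms ring C, the other phenol becomes the chelated 5-OH, and the same methanolic acid transacetalises the MOM ether to methylal, releasing the 3'-OH.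

Compound list
1 | 1,2,4-trimethoxybenzene | COc1ccc(OC)c(OC)c1 | starting material
2 | (2,3,6-trimethoxyphenyl)lithium | [Li]c1c(OC)ccc(OC)c1OC | intermediate
3 | 2,3,6-trimethoxybenzaldehyde | O=Cc1c(OC)ccc(OC)c1OC | intermediate
4 | 3-bromo-2,5,6-trimethoxybenzaldehyde | O=Cc1c(OC)c(Br)cc(OC)c1OC | intermediate
5 | 3-bromo-2,5,6-trimethoxyphenyl formate | O=COc1c(OC)c(Br)cc(OC)c1OC | intermediate
6 | 3-bromo-2,5,6-trimethoxyphenol | Oc1c(OC)c(Br)cc(OC)c1OC | intermediate
7 | 1-bromo-2,4,5-trimethoxy-3-(methoxymethoxy)benzene | COCOc1c(OC)c(Br)cc(OC)c1OC | intermediate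
8 | [2,4,5-trimethoxy-3-(methoxymethoxy)phenyl]lithium | [Li]c1cc(OC)c(OC)c(OCOC)c1OC | intermediate
9 | 1-[2,4,5-trimethoxy-3-(methoxymethoxy)phenyl]ethan-1-one | CC(=O)c1cc(OC)c(OC)c(OCOC)c1OC | intermediate
10 | 4-methoxy-6-methyl-2H-pyran-2-one | COc1cc(C)oc(=O)c1 | starting material
11 | [(4-methoxy-2-oxo-2H-pyran-6-yl)methyl]lithium | [Li]Cc1cc(OC)cc(=O)o1 | intermediate
12 | (4-methoxy-2-oxo-2H-pyran-6-yl)acetic acid | COc1cc(CC(=O)O)oc(=O)c1 | intermediate
13 | 1,1'-carbonyldiimidazole | O=C(n1ccnc1)n1ccnc1 | starting material
14 | 6-[2-(1H-imidazol-1-yl)-2-oxoethyl]-4-methoxy-2H-pyran-2-one | COc1cc(CC(=O)n2ccnc2)oc(=O)c1 | intermediate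
15 | lithium 1-[2,4,5-trimethoxy-3-(methoxymethoxy)phenyl]ethen-1-olate (lithium enolate of 9) | [Li]OC(=C)c1cc(OC)c(OC)c(OCOC)c1OC | intermediate
16 | 1-(4-methoxy-2-oxo-2H-pyran-6-yl)-4-[2,4,5-trimethoxy-3-(methoxymethoxy)phenyl]butane-2,4-dione | COc1cc(CC(=O)CC(=O)c2cc(OC)c(OC)c(OCOC)c2OC)oc(=O)c1 | intermediate
17 | methyl (2E)-3-methoxy-5,7,9-trioxo-9-[2,4,5-trimethoxy-3-(methoxymethoxy)phenyl]non-2-enoate | COC(=O)/C=C(/OC)CC(=O)CC(=O)CC(=O)c1cc(OC)c(OC)c(OCOC)c1OC | intermediate
18 | 1-(2,6-dihydroxy-4-methoxyphenyl)-3-[2,4,5-trimethoxy-3-(methoxymethoxy)phenyl]propane-1,3-dione | COc1cc(O)c(C(=O)CC(=O)c2cc(OC)c(OC)c(OCOC)c2OC)c(O)c1 | intermediate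
19 | 5-hydroxy-7-methoxy-2-[2,4,5-trimethoxy-3-(methoxymethoxy)phenyl]-4H-chromen-4-one | COc1cc(O)c2c(=O)cc(-c3cc(OC)c(OC)c(OCOC)c3OC)oc2c1 | intermediate
20 | 5,3'-dihydroxy-7,2',4',5'-tetramethoxyflavone (5-hydroxy-2-(3-hydroxy-2,4,5-trimethoxyphenyl)-7-methoxy-4H-chromen-4-one) | COc1cc(O)c2c(=O)cc(-c3cc(OC)c(OC)c(O)c3OC)oc2c1 | target

Total step count: 9.
Longest linear sequence: 8 steps (steps 1, 2, 3, 4, 5, 7, 8 and 9 from 1,2,4-trimethoxybenzene); the pyrone branch joins after its single step 6.

Steps most likely to fail

Step 8. The open-chain intermediate may cyclise by aldol condensation from C6 onto the ring B ketone, or fragment by retro-Claisen methanolysis, instead of undergoing the Claisen closure. The fallback buys ring A instead of making it. It sets out from bromide 7: the aryllithium 8 is quenched with CO2 to give 2,4,5-trimethoxy-3-(methoxymethoxy)benzoic acid F1. This acid is coupled (EDC, DMAP, CH2Cl2) to one of the two equivalent phenols of commercial 1-(2,6-dihydroxy-4-methoxyphenyl)ethan-1-one (CC(=O)c1c(O)cc(OC)cc1O), giving 2-acetyl-3-hydroxy-5-methoxyphenyl 2,4,5-trimethoxy-3-(methoxymethoxy)benzoate F2. A Baker–Venkataraman rearrangement (LiN(SiMe3)2, THF, −78 °C to rt, or KOH in pyridine) then moves the aroyl group from oxygen to the acetyl carbon, and the route is rejoined at diketone 18.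

Step 7. Proton transfer from the acidic methylene of imidazolide 14, or from imidazole, to enolate 15 may outrun C-acylation, or 15 may be acylated on oxygen. The fallback reverses the polarity, so that the pyrone fragment is the nucleophile and ring B the acyl donor. It sets out from pyrone 10 and bromide 7. Lithiated pyrone 11 is acylated with N-methoxy-N-methylacetamide to give 4-methoxy-6-(2-oxopropyl)-2H-pyran-2-one F3, which two equivalents of LiN(iPr)2 convert into the dilithium dianion of 4-methoxy-6-(2-oxopropyl)-2H-pyran-2-one F4. Its terminal carbanion is acylated by methyl 2,4,5-trimethoxy-3-(methoxymethoxy)benzoate F5, made from 7 through 8 and methyl chloroformate and used as the limiting partner. This returns to the route at pyrone diketone 16.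

Step 2. Bromine may attack ipso at the formyl-bearing carbon (bromodeformylation) or at C4, eroding regioselectivity. The fallback removes the formyl group from the sequence and installs the phenol oxygen before the bromine. It sets out from 1: the aryllithium 2 is trapped with B(OMe)3 to give dimethyl (2,3,6-trimethoxyphenyl)boronate F6, which is oxidised in the same flask (H2O2, NaOH) to 2,3,6-trimethoxyphenol F7. Acetylation (Ac2O, pyridine) gives 2,3,6-trimethoxyphenyl acetate F8. Its acetoxy group is a poor donor, so NBS bromination should be steered para to the 2-methoxy group, as with guaiacol acetate, to 3-bromo-2,5,6-trimethoxyphenyl acetate F9. Methanolysis (K2CO3, MeOH) returns to the route at phenol 6.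

Further compounds
F1 | step 8 | 2,4,5-trimethoxy-3-(methoxymethoxy)benzoic acid | OC(=O)c1cc(OC)c(OC)c(OCOC)c1OC
F2 | step 8 | 2-acetyl-3-hydroxy-5-methoxyphenyl 2,4,5-trimethoxy-3-(methoxymethoxy)benzoate | CC(=O)c1c(O)cc(OC)cc1OC(=O)c1cc(OC)c(OC)c(OCOC)c1OC
F3 | step 7 | 4-methoxy-6-(2-oxopropyl)-2H-pyran-2-one | COc1cc(CC(C)=O)oc(=O)c1
F4 | step 7 | dilithium dianion of 4-methoxy-6-(2-oxopropyl)-2H-pyran-2-one | [Li]CC(O[Li])=Cc1cc(OC)cc(=O)o1
F5 | step 7 | methyl 2,4,5-trimethoxy-3-(methoxymethoxy)benzoate | COC(=O)c1cc(OC)c(OC)c(OCOC)c1OC
F6 | step 2 | dimethyl (2,3,6-trimethoxyphenyl)boronate | COB(OC)c1c(OC)ccc(OC)c1OC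
F7 | step 2 | 2,3,6-trimethoxyphenol | Oc1c(OC)ccc(OC)c1OC
F8 | step 2 | 2,3,6-trimethoxyphenyl acetate | CC(=O)Oc1c(OC)ccc(OC)c1OC
F9 | step 2 | 3-bromo-2,5,6-trimethoxyphenyl acetate | CC(=O)Oc1c(OC)c(Br)cc(OC)c1OC
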